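All runs are calculated from invented constants.

A ring reading at the end of a flask cannot be a yield, for ring disappears as well as forms. In Friday's run, starting material stays near 0.5% between 2.00 h and 4.00 h, while ring falls from 25.2% to 12.7%. Taken as first order, that reads as 0.343 /h, a half-life of 2.02 h.

in all of them: starting material 0.050 M
- Sunday's: activator 0.44 equiv; run made earlier
- Tuesday's: activator 1.1 equiv; run made earlier
- Friday's: activator 2.4 equiv; run made earlier
- east: activator 0.400 equiv; time 5.0 h
- north: activator 0.800 equiv; time 5.0 h
- south-east: activator 1.50 equiv; time 5.0 h
- south: activator 3.00 equiv; time 5.0 h

- Sunday's (time / h: ring / %, starting material / %): 0.250: 5.4, 69.9; 0.500: 9.0, 52.5; 1.00: 11.4, 37.4; 2.00: 12.1, 23.7; 4.00: 8.2, 14.5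
- Tuesday's (time / h: ring / %, starting material / %): 0.333: 15.4, 40.3; 0.833: 24.6, 17.0; 1.50: 24.8, 7.6; 2.50: 20.8, 3.1; 4.00: 12.6, 0.2
- Friday's (time / h: ring / %, starting material / %): 0.250: 25.2, 23.8; 0.500: 33.7, 7.8; 1.00: 35.0, 0.7; 2.00: 25.2, 0.4; 4.00: 12.7, 0.5

(standard deviation of a reading: 0.5 percentage points)

* [ring] at the end for east, north, south-east, south, in this order
* the course of these numbers from the first flask to the last (falls, then rises / hardly changes / rises all the way / falls all the way / rises, then falls)

- "hardly changes" means that all values lie within two and a half points (for a concentration: within two and a half percent of the largest)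

One number folds this together: the age count, the run time divided by the ring half-life, here 2.47. At that loss, ring born at the start keeps 18.0% at the end. The count is above one, so the birth time of ring matters as well as its amount.

The readings at 4.00 h show the price. Friday's ring peaked higher and earlier than Tuesday's, on twice the activator. Yet 12.7% and 12.6% tie within the scatter. The last hour keeps 71.0%, so the top of the row lies near 0.00447 M. Sunday's 8.2% places east near 0.00291 M, perhaps a little above, as 14.5% of its starting material remains. The count is not enough by itself: it prices age, and Sunday's low reading shows that yield counts too. My reckoning is therefore a rise, a top between Sunday's and Friday's charges, and a gentle fall.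

The forecast gives 0.0032 M, 0.0042 M, 0.0046 M and 0.0047 M, a course that rises all the way, and says “The row keeps rising but flattens”.

The flasks give 0.00260 M, 0.00462 M, 0.00417 M and 0.00397 M: the row rises, then falls, turning at 0.89 equiv.

    starting material + activator → activated form (k = 0.620 /M/min)
    2 starting material → self-condensation product (k = 0.0900 /M/min)
    starting material + activated form → open dimer (k = 6.90 /M/min)
    activated form → ring (k = 0.230 /min)
    ring → over-reaction product A (k = 0.00640 /min)
    ring → over-reaction product B (k = 4.40 × 10⁻⁵ /min)

At the end, south has made more ring than north, since ring and its over-reaction products together stand at 49.5% against 38.4%. But north keeps 24.1% of its ring as ring, south 16.1%, so south's ring is on average the older, within a full run of 2.47 on the age count read from Friday's run.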